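Remark: the locants C1 to C8a are those of the 1,2-dihydronaphthalene of the target and are kept for the same atoms in every open-chain precursor; 3,4-dimethoxyfuran is assumed to lithiate at C2 with n-BuLi, as other 3-alkoxyfurans do.

## Analysis of the target

Target 23 is (1S,2S)-7-hydroxy-1-(4-hydroxy-3,5-dimethoxyphenyl)-6,8-dimethoxy-2,3-dimethyl-1,2-dihydronaphthalene. It has a benzene ring A (C4a, C5 to C8, C8a) fused to a partly saturated ring B (C1 to C4), with the aryl ring C on C1. The two stereocentres are adjacent: C1 is a doubly benzylic methine and C2 an allylic methine bearing a methyl group. Reading the descriptors shows that the C1 aryl group and the C2 methyl group lie on the same face of ring B (cis), so both centres must be set together and cannot be corrected later. The C3=C4 double bond is a trisubstituted, electron-rich styrene: acid protonates C3 to a C4 cation stabilised by the C7 oxygen, and oxidants can aromatise ring B and erase both stereocentres. Six oxygens must be told apart, with one free phenol on each ring (C7 and C4 of ring C), each flanked by two methoxy groups. The difficult part is the C6/C7/C8 oxygen triad next to C8a, which is crowded by the peri C1 aryl group and is awkward to reach by electrophilic ring closure onto a bought arene. The strategy rests on that triad: C8a, C8, C7 and C6 with their oxygens are the four carbons of a 2-substituted 3,4-dimethoxyfuran whose ring oxygen ends on C6, and C4a and C5 (C5 bears only hydrogen) are the two carbons of a terminal alkyne.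

## Retrosynthetic reasoning

**23 to 22 to 21 (O–CH3 bonds).** The furan route delivers its ring oxygen as a free phenol on C6, whereas the target has the phenol on C7. The C6 phenol of 21 is therefore capped as a methyl ether (22), and the two central methyl ethers, C7 on ring A and C4 on ring C, are cut last. This lets both aromatic building blocks be symmetric and commercial. The forward step must distinguish a methoxy group flanked by two oxygens from its neighbours.

**21 to 19 through 20 (C4a–C8a and C5–C6).** Cutting these two bonds opens ring A and ring B together and leaves a furan and an alkyne joined by C1, C2 and the C3=C4 alkene. No other disconnection removes both rings and the whole oxygen triad at once. The forward reaction is an intramolecular [4+2] addition giving the oxygen-bridged adduct 20, which aromatises to 21. The alkene must be Z for the alkyne to reach the furan. C1 and C2 are not touched.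

**19 to 18, 17, 16 (C4a–C5, then oxidation level).** The terminal alkyne carbon C5 is removed as a one-carbon unit, which leads back to the Z-enal 18 and, by redox adjustment, to the Z-enoate 16. A carbonyl olefination at C3 is avoided on purpose. It would have to place the alkynyl group cis to the branched C2 substituent against the steric bias, beside an epimerisable centre.

**16 to 15, 13, 12, 11, 10 (C3–CH3, C4–C4a, C3≡C4).** The C3 methyl group is cut from the alkene, giving ynoate 15. Syn addition of a methyl copper reagent to a 2-alkynoate fixes the Z geometry by mechanism. 15 comes from alkyne 13 (through acetylide 14) by C-acylation, 13 from aldehyde 12 by one-carbon homologation, and 12 from imide 10 through alcohol 11.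

**10 to 8 to 4 + 5 (C2–CH3 and C1–C8a).** Both stereocentres are set under control of one oxazolidinone: enolate methylation (through 9) for C2, and conjugate addition to the cinnamoyl imide 4 for C1. Both new groups enter from the face of the acyl plane away from the benzyl group. For the cis (1S,2S) pattern the group added at C1 must therefore be the furyl group (from 5 through 6 and 7), with ring C already in the acceptor. Adding the aryl group to a furylacryloyl imide of the same auxiliary would give the C1 epimer.

**4 to 1 + 2 (N-acyl bond).** The imide is made from the commercial cinnamic acid 1 and auxiliary 2 through mixed anhydride 3.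

## Alternatives that were turned down

**Alternative 1:** The C1–aryl (ring C) and C2–CH3 bonds are cut together. A ring A styrenyl pinacol boronate A2 would be converted with methyllithium into its ate complex and coupled with the ring C aryl triflate A3 under Pd(OAc)2 and a chiral Mandyphos ligand. The aryl group adds to C1 while methyl shifts from boron to C2, giving the 1,1-diaryl-2-borylpropane A1.
- For: one catalytic enantioselective step sets both centres from achiral parts, with no stoichiometric auxiliary. The central oxygens arrive as methoxymethyl ethers, so no selective demethylation is needed. On both points it is stronger than the chosen route.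
- Against: the alkene carbon C1 sits on an aryl ring substituted at both ortho positions (C8 methoxy and the masked C4 aldehyde), a hindered β-aryl alkenyl boronate. Methyl is a reluctant migrating group. After A1, the C2–B bond still has to become the C2–C3 bond to a methyl-bearing sp2 carbon and ring B has to be closed at C4, several steps at a hindered secondary boronate.
- Comparison: the chosen route gives up catalytic asymmetry and early oxygen differentiation, but it forms rings A and B in one step and sets C1 and C2 with well-understood auxiliary control.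

**Alternative 2:** The C3–C4 and C4–C4a bonds are cut, removing C4 as a one-carbon insert. A cis-3-aryl-2-methylindan-1-one A5 would be treated with trimethylsilyldiazomethane and BF3·OEt2. The diazo carbon adds to the carbonyl and the ring A carbon migrates with loss of N2, giving the 2-tetralone-type ketone A4 (carbonyl at C3).
- For: it is shorter than the chosen route, the indanone is easy to make, and the phenols are already differentiated as silyl ethers.
- Against: C2 is α to the carbonyl in both A5 and A4 and can epimerise via the enol under the Lewis acid, putting the cis relationship at risk. The β-tetralone A4 enolises very readily toward C4, so the methyl addition needed at C3 competes with enolisation. Migration of C2 instead of the aryl carbon, and double insertion, are further risks.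
- Comparison: in the chosen route C2 is α to a carbonyl only in the briefly handled aldehyde 12, and the C3 methyl and the C3=C4 alkene are in place before ring formation.

**Alternative 3:** The C2–C3 and C1–C8a bonds are cut. An aryl propargyl cinnamyl ether A7 would be cyclised with the cationic gold catalyst from (R)-DTBM-SEGPHOS(AuCl)2 and AgSbF6. The alkene attacks the activated alkyne (C2–C3), and the ortho carbon of ring A opens the resulting cyclopropyl gold carbene at C1 (C1–C8a), giving the furan-fused dihydronaphthalene A6.
- For: it is catalytic and enantioselective, builds ring B and both centres in one step from two symmetric syringyl-type halves, transfers the E-alkene geometry by anti addition to the required cis relationship, and carries the central oxygens as methoxymethyl ethers. It is more convergent than the chosen route.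
- Against: the two future methyl carbons are joined through an ether oxygen. Only the allylic C–O bond is activated for reduction; the other is a plain primary alkyl ether and needs ring opening, activation and hydride reduction on a molecule with an acid-sensitive styrene. Reductive cleavage may also move the C3=C4 double bond.
- Comparison: the chosen route carries both methyl groups as methyl groups from the start and pays with a longer linear sequence.

Key step: step 12

## Route

Step 1
Reactants: 1 (E)-3-(3,4,5-trimethoxyphenyl)prop-2-enoic acid (3,4,5-trimethoxycinnamic acid); 2 (S)-4-benzyl-1,3-oxazolidin-2-one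
Product: 4 (4S)-4-benzyl-3-[(2E)-3-(3,4,5-trimethoxyphenyl)prop-2-enoyl]-1,3-oxazolidin-2-one, via mixed pivalic anhydride 3 (not isolated)
Conditions: t-BuCOCl, Et3N, THF, −20 °C; then 2, LiCl, −20 °C → rt
Reagents that add atoms: none
Why: N-acylation of the oxazolidinone through the mixed pivalic anhydride (LiCl/Et3N variant), a standard way to make N-enoyl imides without a strong base.

Step 2
Reactants: 5 3,4-dimethoxyfuran; 4 (4S)-4-benzyl-3-[(2E)-3-(3,4,5-trimethoxyphenyl)prop-2-enoyl]-1,3-oxazolidin-2-one
Product: 8 (4S)-4-benzyl-3-[(3S)-3-(3,4-dimethoxyfuran-2-yl)-3-(3,4,5-trimethoxyphenyl)propanoyl]-1,3-oxazolidin-2-one, via 2-lithio-3,4-dimethoxyfuran 6 (not isolated), via (3,4-dimethoxyfuran-2-yl)magnesium bromide 7 (not isolated)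
Conditions: 5, n-BuLi, THF, −78 → 0 °C; MgBr2·OEt2, 0 °C; CuBr·SMe2 (0.3 equiv), THF/Me2S, −40 °C; then 4, −40 → −10 °C
Reagents that add atoms: none
Why: Copper-catalysed conjugate addition of a heteroaryl magnesium halide to an N-enoyl oxazolidinone (ortho-methoxyaryl reagents are known to add in this way). Magnesium chelates the two imide carbonyls, the enoyl unit is s-cis and the benzyl group shields one face, so the furyl group adds to the open face and sets C1 as S.

Step 3
Reactants: 8 (4S)-4-benzyl-3-[(3S)-3-(3,4-dimethoxyfuran-2-yl)-3-(3,4,5-trimethoxyphenyl)propanoyl]-1,3-oxazolidin-2-one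
Product: 10 (4S)-4-benzyl-3-[(2S,3S)-3-(3,4-dimethoxyfuran-2-yl)-2-methyl-3-(3,4,5-trimethoxyphenyl)propanoyl]-1,3-oxazolidin-2-one, via sodium Z-enolate 9 (not isolated)
Conditions: NaN(SiMe3)2, THF, −78 °C; MeI, −78 → −40 °C
Reagents that add atoms: methyl iodide, CI
Why: Evans alkylation: the chelated Z-enolate 9 takes methyl iodide on the face away from the benzyl group, which sets C2 as S. Methyl and furyl have then entered from the same face of the acyl plane, which corresponds to the cis C1/C2 relationship of ring B.

Step 4
Reactants: 10 (4S)-4-benzyl-3-[(2S,3S)-3-(3,4-dimethoxyfuran-2-yl)-2-methyl-3-(3,4,5-trimethoxyphenyl)propanoyl]-1,3-oxazolidin-2-one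
Product: 11 (2S,3S)-3-(3,4-dimethoxyfuran-2-yl)-2-methyl-3-(3,4,5-trimethoxyphenyl)propan-1-ol
Conditions: LiBH4, MeOH (1 equiv), THF, 0 °C
Reagents that add atoms: none
Why: Reductive removal of the auxiliary by hydride attack at the exocyclic imide carbonyl; no epimerisable intermediate is formed and auxiliary 2 is recovered.

Step 5
Reactants: 11 (2S,3S)-3-(3,4-dimethoxyfuran-2-yl)-2-methyl-3-(3,4,5-trimethoxyphenyl)propan-1-ol
Product: 12 (2S,3S)-3-(3,4-dimethoxyfuran-2-yl)-2-methyl-3-(3,4,5-trimethoxyphenyl)propanal
Conditions: SO3·pyridine, DMSO, i-Pr2NEt, CH2Cl2, 0 °C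
Reagents that add atoms: none
Why: Parikh–Doering oxidation; the non-acidic activated-DMSO conditions at 0 °C spare the electron-rich furan and should keep the α-stereocentre C2 intact.

Step 6
Reactants: 12 (2S,3S)-3-(3,4-dimethoxyfuran-2-yl)-2-methyl-3-(3,4,5-trimethoxyphenyl)propanal
Product: 13 3,4-dimethoxy-2-[(1S,2S)-2-methyl-1-(3,4,5-trimethoxyphenyl)but-3-yn-1-yl]furan
Conditions: dimethyl (1-diazo-2-oxopropyl)phosphonate, K2CO3, MeOH, 0 °C → rt
Reagents that add atoms: dimethyl (1-diazo-2-oxopropyl)phosphonate, CC(=O)C(=[N+]=[N-])P(=O)(OC)OC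
Why: Seyferth–Gilbert homologation in the Ohira–Bestmann variant: the diazophosphonate anion adds to the aldehyde, and loss of dimethyl phosphate and N2 gives an alkylidene carbene whose 1,2-hydrogen shift gives the terminal alkyne (C3≡C4). The mild carbonate base limits epimerisation at C2.

Step 7
Reactants: 13 3,4-dimethoxy-2-[(1S,2S)-2-methyl-1-(3,4,5-trimethoxyphenyl)but-3-yn-1-yl]furan
Product: 15 methyl (4S,5S)-5-(3,4-dimethoxyfuran-2-yl)-4-methyl-5-(3,4,5-trimethoxyphenyl)pent-2-ynoate, via lithium acetylide 14 (not isolated)
Conditions: n-BuLi (1.05 equiv), THF, −78 °C; ClCO2Me, −78 → 0 °C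
Reagents that add atoms: methyl chloroformate, COC(=O)Cl
Why: Deprotonation of the terminal alkyne, which is far more acidic than the furan C–H, and C-acylation of the acetylide. This introduces C4a and activates the triple bond for the next step.

Step 8
Reactants: 15 methyl (4S,5S)-5-(3,4-dimethoxyfuran-2-yl)-4-methyl-5-(3,4,5-trimethoxyphenyl)pent-2-ynoate
Product: 16 methyl (2Z,4S,5S)-5-(3,4-dimethoxyfuran-2-yl)-3,4-dimethyl-5-(3,4,5-trimethoxyphenyl)pent-2-enoate
Conditions: Me2CuLi (from CuI, 2 MeLi), THF, −78 °C; MeOH, −78 °C
Reagents that add atoms: lithium dimethylcuprate, [Li+].C[Cu-]C (formed from methyllithium, [Li]C, and CuI)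
Why: Syn carbocupration of a 2-alkynoate: methyl adds to C3 and copper to C4 on the same side, and protonation at −78 °C with retention leaves the C2 branch cis to the ester. The Z geometry is thus set by mechanism and not by a steric preference.

Step 9
Reactants: 16 methyl (2Z,4S,5S)-5-(3,4-dimethoxyfuran-2-yl)-3,4-dimethyl-5-(3,4,5-trimethoxyphenyl)pent-2-enoate
Product: 17 (2Z,4S,5S)-5-(3,4-dimethoxyfuran-2-yl)-3,4-dimethyl-5-(3,4,5-trimethoxyphenyl)pent-2-en-1-ol
Conditions: i-Bu2AlH (2.5 equiv), CH2Cl2, −78 °C
Reagents that add atoms: none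
Why: 1,2-reduction of the enoate by the aluminium hydride at low temperature; the alkene geometry is not affected.

Step 10
Reactants: 17 (2Z,4S,5S)-5-(3,4-dimethoxyfuran-2-yl)-3,4-dimethyl-5-(3,4,5-trimethoxyphenyl)pent-2-en-1-ol
Product: 18 (2Z,4S,5S)-5-(3,4-dimethoxyfuran-2-yl)-3,4-dimethyl-5-(3,4,5-trimethoxyphenyl)pent-2-enal
Conditions: MnO2, CH2Cl2, rt
Reagents that add atoms: none
Why: Allylic oxidation with MnO2 under neutral conditions, which converts Z-allylic alcohols to Z-enals without isomerisation; 18 should be used at once.

Step 11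
Reactants: 18 (2Z,4S,5S)-5-(3,4-dimethoxyfuran-2-yl)-3,4-dimethyl-5-(3,4,5-trimethoxyphenyl)pent-2-enal
Product: 19 3,4-dimethoxy-2-[(1S,2S,3Z)-2,3-dimethyl-1-(3,4,5-trimethoxyphenyl)hex-3-en-5-yn-1-yl]furan
Conditions: Me3SiCHN2, LiN(i-Pr)2 (1.0 equiv to the diazo compound), THF, −78 °C → rt
Reagents that add atoms: (trimethylsilyl)diazomethane, C[Si](C)(C)C=[N+]=[N-]
Why: Colvin homologation: the lithiated diazo compound adds 1,2 to the enal, Peterson-type loss of Me3SiOLi gives a diazoalkene and then an alkylidene carbene, and its 1,2-shift gives the terminal enyne (C4a≡C5). Aprotic conditions avoid conjugate addition of methanol, and the absence of excess amide base avoids γ-deprotonation at C2.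

Step 12
Reactants: 19 3,4-dimethoxy-2-[(1S,2S,3Z)-2,3-dimethyl-1-(3,4,5-trimethoxyphenyl)hex-3-en-5-yn-1-yl]furan
Product: 21 (1S,2S)-6-hydroxy-7,8-dimethoxy-2,3-dimethyl-1-(3,4,5-trimethoxyphenyl)-1,2-dihydronaphthalene, via oxygen-bridged cycloadduct 20 (not isolated)
Conditions: BHT (0.1 equiv), 1,2-dichlorobenzene (0.01 M, degassed), 180 °C, sealed tube
Reagents that add atoms: none
Why: Thermal intramolecular Diels–Alder reaction of the furan (diene C8a=C8–C7=C6) with the tethered terminal alkyne (dienophile C4a≡C5) gives the 7-oxanorbornadiene 20 by forming C4a–C8a and C5–C6. Heterolysis of the C8a–O bond, helped by the C7 methoxy group through the C8=C7 double bond, and loss of the C6 proton then give phenol 21; this aromatisation is irreversible and drains the reversible cycloaddition. The closest known reaction type is the furan–alkyne intramolecular Diels–Alder/aromatisation route to phenols, which is usually run with three-atom tethers or activated alkynes. Ring A closes as the six-membered carbocycle of the [4+2] addition (both new bonds), and ring B closes through the C4a–C8a bond alone, as the fused six-membered ring spanned by the four-atom tether C1–C2–C3=C4 (type 1 mode). No new stereocentre remains: the bridgehead centres C6 and C8a of 20 become sp2, so both bridgehead diastereomers converge, and C1 and C2 are spectators under neutral conditions. The step needs a reactive conformation, which the Z alkene, the two sp carbons and the branching at C1, C2 and C3 favour by holding the alkyne over the furan; the two methoxy groups raise the diene HOMO and the conjugated alkene lowers the alkyne LUMO. It also needs the bridge to open toward C8a, because only then does the oxygen stay on C6, which carries the hydrogen that is lost, whereas opening at C6–O can only reclose. AuCl3 or PtCl2 are deliberately not used, since their furan–yne pathway through a cyclopropyl carbene would place the hydroxyl on C5.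

Step 13
Reactants: 21 (1S,2S)-6-hydroxy-7,8-dimethoxy-2,3-dimethyl-1-(3,4,5-trimethoxyphenyl)-1,2-dihydronaphthalene
Product: 22 (1S,2S)-6,7,8-trimethoxy-2,3-dimethyl-1-(3,4,5-trimethoxyphenyl)-1,2-dihydronaphthalene
Conditions: MeI, K2CO3, acetone, 50 °C
Reagents that add atoms: methyl iodide, CI
Why: Williamson methylation of the unhindered C6 phenol; the mild base does not affect C1, C2 or the styrene.

Step 14
Reactants: 22 (1S,2S)-6,7,8-trimethoxy-2,3-dimethyl-1-(3,4,5-trimethoxyphenyl)-1,2-dihydronaphthalene
Product: 23 (1S,2S)-7-hydroxy-1-(4-hydroxy-3,5-dimethoxyphenyl)-6,8-dimethoxy-2,3-dimethyl-1,2-dihydronaphthalene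
Conditions: NaSEt (8 equiv), DMF (degassed), 120 °C
Reagents that add atoms: none
Why: Nucleophilic O-demethylation by SN2 attack of the thiolate on a methyl group: in a 1,2,3-trimethoxyarene the central methoxy group is twisted out of the ring plane and its aryloxide is the best leaving group (at C7 it is also para to the C4a vinyl group), so one methyl should be lost from C7 and one from C4 of ring C. Each ring should stop at the mono-phenoxide, and the basic, non-oxidising medium leaves the acid-sensitive styrene and both stereocentres alone.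

## Compound list

1 | (E)-3-(3,4,5-trimethoxyphenyl)prop-2-enoic acid | COc1cc(/C=C/C(=O)O)cc(OC)c1OC | starting material
2 | (S)-4-benzyl-1,3-oxazolidin-2-one | O=C1N[C@@H](Cc2ccccc2)CO1 | starting material
3 | (E)-3-(3,4,5-trimethoxyphenyl)prop-2-enoic pivalic anhydride | COc1cc(/C=C/C(=O)OC(=O)C(C)(C)C)cc(OC)c1OC | intermediate
4 | (4S)-4-benzyl-3-[(2E)-3-(3,4,5-trimethoxyphenyl)prop-2-enoyl]-1,3-oxazolidin-2-one | COc1cc(/C=C/C(=O)N2[C@@H](Cc3ccccc3)COC2=O)cc(OC)c1OC | intermediate
5 | 3,4-dimethoxyfuran | COc1cocc1OC | starting material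
6 | 2-lithio-3,4-dimethoxyfuran | COc1coc([Li])c1OC | intermediate
7 | (3,4-dimethoxyfuran-2-yl)magnesium bromide | COc1coc([Mg]Br)c1OC | intermediate
8 | (4S)-4-benzyl-3-[(3S)-3-(3,4-dimethoxyfuran-2-yl)-3-(3,4,5-trimethoxyphenyl)propanoyl]-1,3-oxazolidin-2-one | COc1cc([C@@H](c2occ(OC)c2OC)CC(=O)N2[C@@H](Cc3ccccc3)COC2=O)cc(OC)c1OC | intermediate
9 | sodium (Z)-enolate of 8 | [Na+].[O-]/C(=C\[C@H](c1occ(OC)c1OC)c1cc(OC)c(OC)c(OC)c1)N1[C@@H](Cc2ccccc2)COC1=O | intermediate
10 | (4S)-4-benzyl-3-[(2S,3S)-3-(3,4-dimethoxyfuran-2-yl)-2-methyl-3-(3,4,5-trimethoxyphenyl)propanoyl]-1,3-oxazolidin-2-one | COc1cc([C@@H](c2occ(OC)c2OC)[C@H](C)C(=O)N2[C@@H](Cc3ccccc3)COC2=O)cc(OC)c1OC | intermediate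
11 | (2S,3S)-3-(3,4-dimethoxyfuran-2-yl)-2-methyl-3-(3,4,5-trimethoxyphenyl)propan-1-ol | COc1cc([C@@H](c2occ(OC)c2OC)[C@H](C)CO)cc(OC)c1OC | intermediate
12 | (2S,3S)-3-(3,4-dimethoxyfuran-2-yl)-2-methyl-3-(3,4,5-trimethoxyphenyl)propanal | COc1cc([C@@H](c2occ(OC)c2OC)[C@H](C)C=O)cc(OC)c1OC | intermediate
13 | 3,4-dimethoxy-2-[(1S,2S)-2-methyl-1-(3,4,5-trimethoxyphenyl)but-3-yn-1-yl]furan | COc1cc([C@@H](c2occ(OC)c2OC)[C@H](C)C#C)cc(OC)c1OC | intermediate
14 | lithium acetylide of 13 | COc1cc([C@@H](c2occ(OC)c2OC)[C@H](C)C#C[Li])cc(OC)c1OC | intermediate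
15 | methyl (4S,5S)-5-(3,4-dimethoxyfuran-2-yl)-4-methyl-5-(3,4,5-trimethoxyphenyl)pent-2-ynoate | COc1cc([C@@H](c2occ(OC)c2OC)[C@H](C)C#CC(=O)OC)cc(OC)c1OC | intermediate
16 | methyl (2Z,4S,5S)-5-(3,4-dimethoxyfuran-2-yl)-3,4-dimethyl-5-(3,4,5-trimethoxyphenyl)pent-2-enoate | COc1cc([C@@H](c2occ(OC)c2OC)[C@H](C)/C(C)=C\C(=O)OC)cc(OC)c1OC | intermediate
17 | (2Z,4S,5S)-5-(3,4-dimethoxyfuran-2-yl)-3,4-dimethyl-5-(3,4,5-trimethoxyphenyl)pent-2-en-1-ol | COc1cc([C@@H](c2occ(OC)c2OC)[C@H](C)/C(C)=C\CO)cc(OC)c1OC | intermediate
18 | (2Z,4S,5S)-5-(3,4-dimethoxyfuran-2-yl)-3,4-dimethyl-5-(3,4,5-trimethoxyphenyl)pent-2-enal | COc1cc([C@@H](c2occ(OC)c2OC)[C@H](C)/C(C)=C\C=O)cc(OC)c1OC | intermediate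
19 | 3,4-dimethoxy-2-[(1S,2S,3Z)-2,3-dimethyl-1-(3,4,5-trimethoxyphenyl)hex-3-en-5-yn-1-yl]furan | COc1cc([C@@H](c2occ(OC)c2OC)[C@H](C)/C(C)=C\C#C)cc(OC)c1OC | intermediate
20 | (1S,2S)-6,8a-epoxy-7,8-dimethoxy-2,3-dimethyl-1-(3,4,5-trimethoxyphenyl)-1,2,6,8a-tetrahydronaphthalene (either bridgehead diastereomer) | COc1cc([C@@H]2[C@H](C)C(C)=CC3=CC4OC23C(OC)=C4OC)cc(OC)c1OC | intermediate
21 | (1S,2S)-6-hydroxy-7,8-dimethoxy-2,3-dimethyl-1-(3,4,5-trimethoxyphenyl)-1,2-dihydronaphthalene | COc1cc([C@H]2c3c(cc(O)c(OC)c3OC)C=C(C)[C@H]2C)cc(OC)c1OC | intermediate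
22 | (1S,2S)-6,7,8-trimethoxy-2,3-dimethyl-1-(3,4,5-trimethoxyphenyl)-1,2-dihydronaphthalene | COc1cc([C@H]2c3c(cc(OC)c(OC)c3OC)C=C(C)[C@H]2C)cc(OC)c1OC | intermediate
23 | (1S,2S)-7-hydroxy-1-(4-hydroxy-3,5-dimethoxyphenyl)-6,8-dimethoxy-2,3-dimethyl-1,2-dihydronaphthalene | COc1cc([C@H]2c3c(cc(OC)c(O)c3OC)C=C(C)[C@H]2C)cc(OC)c1O | target

## Step count and least certain steps

Total: 14 steps. Longest linear sequence: 14 steps (1 to 23); furan 5 enters in step 2.

**Step 12 (key step).** The cycloaddition of an unactivated alkyne over a four-atom tether may be too slow at temperatures the substrate tolerates. A thermal 1,5-hydrogen shift from C2 to the alkyne terminus could then compete, forming a vinylallene and losing the C2 configuration. The bridge of 20 may also open toward C6 and go on to skeletal shifts, and traces of oxygen could aromatise ring B. Fallback, from 19 and back at 21: the dienophile is activated with a removable ester on C5. The acetylide of 19 (n-BuLi, THF, −78 °C) is acylated with allyl chloroformate to give prop-2-en-1-yl (4Z,6S,7S)-7-(3,4-dimethoxyfuran-2-yl)-5,6-dimethyl-7-(3,4,5-trimethoxyphenyl)hept-4-en-2-ynoate F1. The ynoate should cyclise and aromatise in toluene at about 110 °C to the salicylate prop-2-en-1-yl (5S,6S)-2-hydroxy-3,4-dimethoxy-6,7-dimethyl-5-(3,4,5-trimethoxyphenyl)-5,6-dihydronaphthalene-1-carboxylate F2. Pd(PPh3)4 with morpholine removes the allyl group to give (5S,6S)-2-hydroxy-3,4-dimethoxy-6,7-dimethyl-5-(3,4,5-trimethoxyphenyl)-5,6-dihydronaphthalene-1-carboxylic acid F3. This ortho-hydroxy, para-methoxy benzoic acid should lose CO2 on warming in DMSO with catalytic Ag2CO3 and acetic acid, which gives 21.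

**Step 14.** Loss of the C8 methyl group may compete with loss of the C7 methyl group, because both methoxy groups are twisted out of the ring plane. The second ring may react incompletely, or a ring may lose two methyl groups on long heating. Fallback, from 22 and back at 23: the control element is changed from leaving-group ability to chelation. With BCl3 in CH2Cl2 (−78 → 0 °C) boron is held between two adjacent oxygens, which only the central methoxy group of each triad can offer from both sides, and chloride removes that methyl group. The styrene must be protected from the acid by low temperature and a buffered quench. This fallback makes no new compound (F0).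

**Step 2.** A 2-furyl group is transferred from copper reluctantly, so conjugate addition may be slow, and attack of the organomagnesium reagent at the imide carbonyls or eroded facial selectivity may follow. Fallback, from 4 and 5 and back at 8: a Friedel–Crafts-type conjugate addition. Imide 4 is activated as its chelate with Me2AlCl (CH2Cl2, −78 °C) and attacked by the neutral, strongly nucleophilic furan 5 (in excess) at C2. The chelate geometry and the shielded face are the same, so the same configuration at C1 is expected. This fallback makes no new compound (F0).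

**Step 11.** The diazo anion may add in conjugate fashion, or residual base may deprotonate C2 (the γ-position of the enal), which would scramble both the alkene geometry and the C2 centre. Fallback, from 18 and back at 19: Ramirez dibromo-olefination (CBr4, PPh3, Zn, CH2Cl2, 0 °C) gives 2-[(1S,2S,3Z)-6,6-dibromo-2,3-dimethyl-1-(3,4,5-trimethoxyphenyl)hexa-3,5-dien-1-yl]-3,4-dimethoxyfuran F4, and n-BuLi (2 equiv, THF, −78 °C; Corey–Fuchs) then gives 19.

**Step 6.** The carbonate base may epimerise C2 of aldehyde 12 before homologation is complete. Fallback, from 12 and back at 15: dibromo-olefination (CBr4, PPh3, Zn) gives 2-[(1S,2S)-4,4-dibromo-2-methyl-1-(3,4,5-trimethoxyphenyl)but-3-en-1-yl]-3,4-dimethoxyfuran F5. n-BuLi (2 equiv, −78 °C) converts it into acetylide 14, which is trapped with methyl chloroformate to give 15 directly, without isolating 13.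

## Further compounds

F1 | step 12 | prop-2-en-1-yl (4Z,6S,7S)-7-(3,4-dimethoxyfuran-2-yl)-5,6-dimethyl-7-(3,4,5-trimethoxyphenyl)hept-4-en-2-ynoate | COc1cc([C@@H](c2occ(OC)c2OC)[C@H](C)/C(C)=C\C#CC(=O)OCC=C)cc(OC)c1OC
F2 | step 12 | prop-2-en-1-yl (5S,6S)-2-hydroxy-3,4-dimethoxy-6,7-dimethyl-5-(3,4,5-trimethoxyphenyl)-5,6-dihydronaphthalene-1-carboxylate | COc1cc([C@H]2c3c(c(C(=O)OCC=C)c(O)c(OC)c3OC)C=C(C)[C@H]2C)cc(OC)c1OC
F3 | step 12 | (5S,6S)-2-hydroxy-3,4-dimethoxy-6,7-dimethyl-5-(3,4,5-trimethoxyphenyl)-5,6-dihydronaphthalene-1-carboxylic acid | COc1cc([C@H]2c3c(c(C(=O)O)c(O)c(OC)c3OC)C=C(C)[C@H]2C)cc(OC)c1OC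
F4 | step 11 | 2-[(1S,2S,3Z)-6,6-dibromo-2,3-dimethyl-1-(3,4,5-trimethoxyphenyl)hexa-3,5-dien-1-yl]-3,4-dimethoxyfuran | COc1cc([C@@H](c2occ(OC)c2OC)[C@H](C)/C(C)=C\C=C(Br)Br)cc(OC)c1OC
F5 | step 6 | 2-[(1S,2S)-4,4-dibromo-2-methyl-1-(3,4,5-trimethoxyphenyl)but-3-en-1-yl]-3,4-dimethoxyfuran | COc1cc([C@@H](c2occ(OC)c2OC)[C@H](C)C=C(Br)Br)cc(OC)c1OC
F0 | step 14 | none | none
F0 | step 2 | none | none
A1 | alternative 1 | pinacol boronate of 1-[2-(1,3-dioxolan-2-yl)-4,6-dimethoxy-5-(methoxymethoxy)phenyl]-1-[3,5-dimethoxy-4-(methoxymethoxy)phenyl]propan-2-yl, both centres set | COc1cc([C@@H](c2c(C3OCCO3)cc(OC)c(OCOC)c2OC)[C@H](C)B2OC(C)(C)C(C)(C)O2)cc(OC)c1OCOC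
A2 | alternative 1 | 2-[(E)-2-[2-(1,3-dioxolan-2-yl)-4,6-dimethoxy-5-(methoxymethoxy)phenyl]ethenyl]-4,4,5,5-tetramethyl-1,3,2-dioxaborolane | COc1cc(C2OCCO2)c(/C=C/B2OC(C)(C)C(C)(C)O2)c(OC)c1OCOC
A3 | alternative 1 | 3,5-dimethoxy-4-(methoxymethoxy)phenyl trifluoromethanesulfonate | COc1cc(OS(=O)(=O)C(F)(F)F)cc(OC)c1OCOC
A4 | alternative 2 | cis-7-(tert-butyldimethylsilyloxy)-1-[4-(tert-butyldimethylsilyloxy)-3,5-dimethoxyphenyl]-6,8-dimethoxy-2-methyl-3-oxo-1,2,3,4-tetrahydronaphthalene (target numbering) | COc1cc([C@H]2c3c(cc(OC)c(O[Si](C)(C)C(C)(C)C)c3OC)CC(=O)[C@H]2C)cc(OC)c1O[Si](C)(C)C(C)(C)C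
A5 | alternative 2 | cis-5-(tert-butyldimethylsilyloxy)-3-[4-(tert-butyldimethylsilyloxy)-3,5-dimethoxyphenyl]-4,6-dimethoxy-2-methylindan-1-one | COc1cc([C@H]2c3c(cc(OC)c(O[Si](C)(C)C(C)(C)C)c3OC)C(=O)[C@H]2C)cc(OC)c1O[Si](C)(C)C(C)(C)C
A6 | alternative 3 | 1-aryl-1,2-dihydronaphthalene with a furan ring fused across C2 and C3, bearing methoxymethyl ethers on the C7 oxygen and on the C4 oxygen of ring C | COc1cc([C@H]2c3c(cc(OC)c(OCOC)c3OC)C=C4COC[C@@H]24)cc(OC)c1OCOC
A7 | alternative 3 | 5-[3-{[(2E)-3-[3,5-dimethoxy-4-(methoxymethoxy)phenyl]prop-2-en-1-yl]oxy}prop-1-yn-1-yl]-1,3-dimethoxy-2-(methoxymethoxy)benzene | COc1cc(C#CCOC/C=C/c2cc(OC)c(OCOC)c(OC)c2)cc(OC)c1OCOC
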